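**Retrosynthetic overview**
1. Target 24 ⇐ silyl ether 23 ⇐ tertiary hydroxylactam 21. The peri-naphthol closes onto an N-acyliminium ion under a chiral phosphoric acid; this forms the naphthofuran ring last and sets the only stereocentre.
2. 21 ⇐ C3–H lactam 16, by benzyl protection of both naphthols, carbanion oxygenation at C3 and hydrogenolysis.
3. 16 ⇐ hydroxylactam 14 + naphthol 8: the key C–C bond, made by an intermolecular Betti-type (phenolic) Mannich reaction of an N-acyliminium ion.
4. 14 (isoindolinone ring) ⇐ 3-methoxybenzoyl chloride + O-silylated ethanolamine, by amide-directed ortho-lithiation and formylation.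
5. 8 (naphthalene ring, built first) ⇐ 4-(benzyloxy)benzaldehyde + diethyl succinate, by Stobbe condensation and cyclisation.

Step 13 is written for the phosphoric acid enantiomer that gives the (S)-spirocentre; the sense of induction is not predictable, so it is established in the first run.

**Step 1**
Reactants: 1 4-(benzyloxy)benzaldehyde; 2 diethyl succinate
Product: 3 (E)-4-[4-(benzyloxy)phenyl]-3-(ethoxycarbonyl)but-3-enoic acid
Conditions: KOtBu, t-BuOH, reflux; then aq. HCl
Reagents that add atoms: none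
Why: Stobbe condensation (aldol addition, lactonisation, eliminative ring opening) gives the (E)-half-ester, in which the aryl group is cis to CH2CO2H as the next ring closure needs.

**Step 2**
Reactants: 3 (E)-4-[4-(benzyloxy)phenyl]-3-(ethoxycarbonyl)but-3-enoic acid
Product: 5 ethyl 4-acetoxy-6-(benzyloxy)-2-naphthoate, via naphthol ester 4 (not isolated)
Conditions: Ac2O, NaOAc, reflux
Reagents that add atoms: acetic anhydride, CC(=O)OC(C)=O
Why: Intramolecular Friedel–Crafts acylation of the activated acid onto the only kind of ortho position closes the second ring, and the resulting naphthol 4 is acetylated in situ.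

**Step 3**
Reactants: 5 ethyl 4-acetoxy-6-(benzyloxy)-2-naphthoate
Product: 6 7-(benzyloxy)-3-(hydroxymethyl)naphthalen-1-ol
Conditions: LiAlH4, THF, 0 °C → rt; aq. NaOH work-up
Reagents that add atoms: none
Why: Hydride reduction converts the ethyl ester into the primary alcohol and cleaves the aryl acetate in one operation, while the benzyl ether is inert.

**Step 4**
Reactants: 6 7-(benzyloxy)-3-(hydroxymethyl)naphthalen-1-ol
Product: 7 3-(acetoxymethyl)-7-(benzyloxy)naphthalen-1-yl acetate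
Conditions: Ac2O, pyridine, 4-(dimethylamino)pyridine (cat.), CH2Cl2, rt
Reagents that add atoms: acetic anhydride, CC(=O)OC(C)=O
Why: Exhaustive acetylation makes the benzylic oxygen hydrogenolysable and masks the 1-OH as an acetate that deactivates its ring toward electrophiles in step 9.

**Step 5**
Reactants: 7 3-(acetoxymethyl)-7-(benzyloxy)naphthalen-1-yl acetate
Product: 8 7-hydroxy-3-methylnaphthalen-1-yl acetate
Conditions: H2 (1 atm), 10% Pd/C, EtOAc, rt
Reagents that add atoms: none
Why: Catalytic hydrogenolysis cleaves the O-benzyl ether and the naphthylmethyl C–OAc bond (giving the 3-methyl group) but not the aryl acetate, so the two naphthol oxygens emerge differentiated.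

**Step 6**
Reactants: 9 2-aminoethanol
Product: 10 2-[(tert-butyldiphenylsilyl)oxy]ethan-1-amine
Conditions: TBDPSCl, imidazole, CH2Cl2, 0 °C → rt
Reagents that add atoms: tert-butyl(chloro)diphenylsilane, CC(C)(C)[Si](Cl)(c1ccccc1)c1ccccc1
Why: Chemoselective O-silylation, because any Si–N bond formed is hydrolysed on aqueous work-up.

**Step 7**
Reactants: 11 3-methoxybenzoyl chloride; 10 2-[(tert-butyldiphenylsilyl)oxy]ethan-1-amine
Product: 12 N-{2-[(tert-butyldiphenylsilyl)oxy]ethyl}-3-methoxybenzamide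
Conditions: Et3N, CH2Cl2, 0 °C → rt
Reagents that add atoms: none
Why: Straightforward N-acylation of a primary amine by an acid chloride.

**Step 8**
Reactants: 12 N-{2-[(tert-butyldiphenylsilyl)oxy]ethyl}-3-methoxybenzamide
Product: 14 3-hydroxy-4-methoxy-2-{2-[(tert-butyldiphenylsilyl)oxy]ethyl}isoindolin-1-one (racemic), via formyl amide 13 (not isolated)
Conditions: s-BuLi (2.2 equiv), TMEDA, THF, −78 °C; DMF, −78 → 0 °C; aq. NH4Cl
Reagents that add atoms: N,N-dimethylformamide, CN(C)C=O
Why: Directed ortho-metalation, in which the lithium amidate and the methoxy group cooperate to place lithium on the carbon between them; formylation gives 13, which closes to the hydroxylactam (the stereocentre is racemic and is erased in step 9).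

**Step 9**
Reactants: 14 3-hydroxy-4-methoxy-2-{2-[(tert-butyldiphenylsilyl)oxy]ethyl}isoindolin-1-one; 8 7-hydroxy-3-methylnaphthalen-1-yl acetate
Product: 16 7-hydroxy-8-(7-methoxy-3-oxo-2-{2-[(tert-butyldiphenylsilyl)oxy]ethyl}isoindolin-1-yl)-3-methylnaphthalen-1-yl acetate (racemic), via N-acyliminium ion 15 (not isolated)
Conditions: p-TsOH·H2O (20 mol%), 4 Å MS, 1,2-dichloroethane, rt → 60 °C
Reagents that add atoms: none
Why: Betti-type phenolic Mannich reaction, in which acid ionises 14 to N-acyliminium ion 15 and the 2-naphthol attacks through its α-carbon ortho to the free OH (the acetoxy ring is deactivated); the new CH stereocentre is racemic and is erased in steps 11–13.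

**Step 10**
Reactants: 16 7-hydroxy-8-(7-methoxy-3-oxo-2-{2-[(tert-butyldiphenylsilyl)oxy]ethyl}isoindolin-1-yl)-3-methylnaphthalen-1-yl acetate
Product: 18 3-[2,8-bis(benzyloxy)-6-methylnaphthalen-1-yl]-4-methoxy-2-{2-[(tert-butyldiphenylsilyl)oxy]ethyl}isoindolin-1-one (racemic), via diol 17 (not isolated)
Conditions: K2CO3, MeOH, rt, argon; evaporate; BnBr, K2CO3, DMF, 60 °C
Reagents that add atoms: benzyl bromide, BrCc1ccccc1
Why: Methanolysis frees the peri-naphthol and Williamson etherification of both phenoxides gives base-stable benzyl ethers that are later removed together under neutral conditions.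

**Step 11**
Reactants: 18 3-[2,8-bis(benzyloxy)-6-methylnaphthalen-1-yl]-4-methoxy-2-{2-[(tert-butyldiphenylsilyl)oxy]ethyl}isoindolin-1-one
Product: 20 3-[2,8-bis(benzyloxy)-6-methylnaphthalen-1-yl]-3-hydroxy-4-methoxy-2-{2-[(tert-butyldiphenylsilyl)oxy]ethyl}isoindolin-1-one (racemic; ring tautomer of the 2-aroylbenzamide), via hydroperoxide 19 (not isolated)
Conditions: KN(SiMe3)2, THF, −78 °C; O2, P(OEt)3, −78 → −20 °C; aq. NH4Cl
Reagents that add atoms: dioxygen, O=O
Why: The C3–H is doubly benzylic and α to the lactam nitrogen, so deprotonation gives a stabilised 1-oxidoisoindole carbanion that is trapped by O2 and reduced in situ by the phosphite (carbanion autoxidation/hydroxylation); the stereocentre is racemic and is ionised in step 13.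

**Step 12**
Reactants: 20 3-[2,8-bis(benzyloxy)-6-methylnaphthalen-1-yl]-3-hydroxy-4-methoxy-2-{2-[(tert-butyldiphenylsilyl)oxy]ethyl}isoindolin-1-one
Product: 21 3-(2,8-dihydroxy-6-methylnaphthalen-1-yl)-3-hydroxy-4-methoxy-2-{2-[(tert-butyldiphenylsilyl)oxy]ethyl}isoindolin-1-one (racemic)
Conditions: H2 (1 atm), 10% Pd/C, NaHCO3 (solid), EtOAc, rt; filter, use crude
Reagents that add atoms: none
Why: Hydrogenolysis of the two aryl benzyl ethers is fast and neutral, spares the tertiary hemiaminal and the silyl ether, and is done before the benzylic spiro C–O bond exists.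

**Step 13**
Reactants: 21 3-(2,8-dihydroxy-6-methylnaphthalen-1-yl)-3-hydroxy-4-methoxy-2-{2-[(tert-butyldiphenylsilyl)oxy]ethyl}isoindolin-1-one
Product: 23 (S)-3'-hydroxy-7-methoxy-7'-methyl-2-{2-[(tert-butyldiphenylsilyl)oxy]ethyl}spiro[isoindoline-1,2'-naphtho[1,8-bc]furan]-3-one, via N-acyliminium ion 22 (not isolated)
Conditions: 3,3'-bis(2,4,6-triisopropylphenyl)-1,1'-binaphthyl-2,2'-diyl hydrogen phosphate (10 mol%, using the enantiomer that gives (S)-23), 4 Å MS, toluene–CH2Cl2, −20 → 0 °C; stop at full conversion; recrystallise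
Reagents that add atoms: none
Why: Enantioselective Brønsted acid-catalysed N-acyliminium spirocyclisation, in which the chiral phosphate ion-pairs with planar cation 22 and hydrogen-bonds the naphthol so that the peri-OH adds to one face, setting the (S)-N,O-ketal centre while the silylated side chain cannot compete.

**Step 14**
Reactants: 23 (S)-3'-hydroxy-7-methoxy-7'-methyl-2-{2-[(tert-butyldiphenylsilyl)oxy]ethyl}spiro[isoindoline-1,2'-naphtho[1,8-bc]furan]-3-one
Product: 24 (S)-3'-hydroxy-2-(2-hydroxyethyl)-7-methoxy-7'-methylspiro[isoindoline-1,2'-naphtho[1,8-bc]furan]-3-one (CNP0434366.2)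
Conditions: Bu4NF, AcOH, THF, 0 °C → rt
Reagents that add atoms: none
Why: Buffered fluoride desilylation frees the primary alcohol without acid, so the N,O-ketal is not ionised and the spirocentre keeps its configuration.

**Compound list**
1 | 4-(benzyloxy)benzaldehyde | O=Cc1ccc(OCc2ccccc2)cc1 | starting material
2 | diethyl succinate | CCOC(=O)CCC(=O)OCC | starting material
3 | (E)-4-[4-(benzyloxy)phenyl]-3-(ethoxycarbonyl)but-3-enoic acid | OC(=O)C/C(C(=O)OCC)=C\c1ccc(OCc2ccccc2)cc1 | intermediate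
4 | ethyl 6-(benzyloxy)-4-hydroxy-2-naphthoate | CCOC(=O)c1cc(O)c2cc(OCc3ccccc3)ccc2c1 | intermediate (not isolated)
5 | ethyl 4-acetoxy-6-(benzyloxy)-2-naphthoate | CCOC(=O)c1cc(OC(C)=O)c2cc(OCc3ccccc3)ccc2c1 | intermediate
6 | 7-(benzyloxy)-3-(hydroxymethyl)naphthalen-1-ol | OCc1cc(O)c2cc(OCc3ccccc3)ccc2c1 | intermediate
7 | 3-(acetoxymethyl)-7-(benzyloxy)naphthalen-1-yl acetate | CC(=O)OCc1cc(OC(C)=O)c2cc(OCc3ccccc3)ccc2c1 | intermediate
8 | 7-hydroxy-3-methylnaphthalen-1-yl acetate | CC(=O)Oc1cc(C)cc2ccc(O)cc12 | intermediate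
9 | 2-aminoethanol | NCCO | starting material
10 | 2-[(tert-butyldiphenylsilyl)oxy]ethan-1-amine | NCCO[Si](c1ccccc1)(c1ccccc1)C(C)(C)C | intermediate
11 | 3-methoxybenzoyl chloride | COc1cccc(C(=O)Cl)c1 | starting material
12 | N-{2-[(tert-butyldiphenylsilyl)oxy]ethyl}-3-methoxybenzamide | COc1cccc(C(=O)NCCO[Si](c2ccccc2)(c2ccccc2)C(C)(C)C)c1 | intermediate
13 | 2-formyl-3-methoxy-N-{2-[(tert-butyldiphenylsilyl)oxy]ethyl}benzamide | COc1cccc(C(=O)NCCO[Si](c2ccccc2)(c2ccccc2)C(C)(C)C)c1C=O | intermediate (not isolated)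
14 | 3-hydroxy-4-methoxy-2-{2-[(tert-butyldiphenylsilyl)oxy]ethyl}isoindolin-1-one (racemic) | COc1cccc2c1C(O)N(CCO[Si](c1ccccc1)(c1ccccc1)C(C)(C)C)C2=O | intermediate
15 | 4-methoxy-1-oxo-2-{2-[(tert-butyldiphenylsilyl)oxy]ethyl}-1H-isoindol-2-ium (N-acyliminium ion) | COc1cccc2c1C=[N+](CCO[Si](c1ccccc1)(c1ccccc1)C(C)(C)C)C2=O | intermediate (not isolated)
16 | 7-hydroxy-8-(7-methoxy-3-oxo-2-{2-[(tert-butyldiphenylsilyl)oxy]ethyl}isoindolin-1-yl)-3-methylnaphthalen-1-yl acetate (racemic) | COc1cccc2c1C(c1c(O)ccc3cc(C)cc(OC(C)=O)c13)N(CCO[Si](c1ccccc1)(c1ccccc1)C(C)(C)C)C2=O | intermediate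
17 | 3-(2,8-dihydroxy-6-methylnaphthalen-1-yl)-4-methoxy-2-{2-[(tert-butyldiphenylsilyl)oxy]ethyl}isoindolin-1-one (racemic) | COc1cccc2c1C(c1c(O)ccc3cc(C)cc(O)c13)N(CCO[Si](c1ccccc1)(c1ccccc1)C(C)(C)C)C2=O | intermediate (not isolated)
18 | 3-[2,8-bis(benzyloxy)-6-methylnaphthalen-1-yl]-4-methoxy-2-{2-[(tert-butyldiphenylsilyl)oxy]ethyl}isoindolin-1-one (racemic) | COc1cccc2c1C(c1c(OCc3ccccc3)ccc3cc(C)cc(OCc4ccccc4)c13)N(CCO[Si](c1ccccc1)(c1ccccc1)C(C)(C)C)C2=O | intermediate
19 | 3-[2,8-bis(benzyloxy)-6-methylnaphthalen-1-yl]-3-hydroperoxy-4-methoxy-2-{2-[(tert-butyldiphenylsilyl)oxy]ethyl}isoindolin-1-one (racemic) | COc1cccc2c1C(OO)(c1c(OCc3ccccc3)ccc3cc(C)cc(OCc4ccccc4)c13)N(CCO[Si](c1ccccc1)(c1ccccc1)C(C)(C)C)C2=O | intermediate (not isolated)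
20 | 3-[2,8-bis(benzyloxy)-6-methylnaphthalen-1-yl]-3-hydroxy-4-methoxy-2-{2-[(tert-butyldiphenylsilyl)oxy]ethyl}isoindolin-1-one (racemic) | COc1cccc2c1C(O)(c1c(OCc3ccccc3)ccc3cc(C)cc(OCc4ccccc4)c13)N(CCO[Si](c1ccccc1)(c1ccccc1)C(C)(C)C)C2=O | intermediate
21 | 3-(2,8-dihydroxy-6-methylnaphthalen-1-yl)-3-hydroxy-4-methoxy-2-{2-[(tert-butyldiphenylsilyl)oxy]ethyl}isoindolin-1-one (racemic) | COc1cccc2c1C(O)(c1c(O)ccc3cc(C)cc(O)c13)N(CCO[Si](c1ccccc1)(c1ccccc1)C(C)(C)C)C2=O | intermediate
22 | 3-(2,8-dihydroxy-6-methylnaphthalen-1-yl)-4-methoxy-1-oxo-2-{2-[(tert-butyldiphenylsilyl)oxy]ethyl}-1H-isoindol-2-ium (N-acyliminium ion) | COc1cccc2c1C(c1c(O)ccc3cc(C)cc(O)c13)=[N+](CCO[Si](c1ccccc1)(c1ccccc1)C(C)(C)C)C2=O | intermediate (not isolated)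
23 | (S)-3'-hydroxy-7-methoxy-7'-methyl-2-{2-[(tert-butyldiphenylsilyl)oxy]ethyl}spiro[isoindoline-1,2'-naphtho[1,8-bc]furan]-3-one | COc1cccc2c1[C@]1(Oc3cc(C)cc4ccc(O)c1c34)N(CCO[Si](c1ccccc1)(c1ccccc1)C(C)(C)C)C2=O | intermediate
24 | (S)-3'-hydroxy-2-(2-hydroxyethyl)-7-methoxy-7'-methylspiro[isoindoline-1,2'-naphtho[1,8-bc]furan]-3-one | COc1cccc2c1[C@]1(Oc3cc(C)cc4ccc(O)c1c34)N(CCO)C2=O | target

**Step count**
Total: 14 steps. Longest linear sequence: 11 steps (steps 1–5, then 9–14).

**Three steps most likely to fail, with fallbacks**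

Step 13 (enantioselective spirocyclisation). The risks are low ee with an N-alkyl N-acyliminium ion and erosion of ee if the product re-ionises. The fallback sets out from 21 and comes back at 23. Compound 21 is closed with an achiral acid (diphenyl phosphate, CH2Cl2) to the racemic spiro N,O-ketal, racemic 3'-hydroxy-7-methoxy-7'-methyl-2-{2-[(tert-butyldiphenylsilyl)oxy]ethyl}spiro[isoindoline-1,2'-naphtho[1,8-bc]furan]-3-one F1. Its phenol is acylated with (1S)-(−)-camphanic chloride (Et3N, 4-(dimethylamino)pyridine) and the two diastereomeric esters are separated by chromatography and crystallisation. The ester that carries the spiro configuration of 23 (assigned by X-ray), the (1S,4R)-camphanate of 23 F2, is cleaved with K2CO3 in MeOH to return to 23.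

Step 9 (Mannich C–C bond). The risk is that the peri-acetoxy group hinders attack at the naphthol α-carbon. The fallback sets out from 14 (with 8) and comes back at 16. Compound 14 is desilylated with Bu4NF and closed with catalytic p-TsOH to the tricyclic N,O-acetal 9-methoxy-2,3-dihydrooxazolo[2,3-a]isoindol-5(9bH)-one F3. TiCl4 (CH2Cl2, −78 → 0 °C) opens F3 to a titanium-bound N-acyliminium alkoxide, and the titanium naphtholate of 8 delivers its ortho carbon to it, giving 7-hydroxy-8-[2-(2-hydroxyethyl)-7-methoxy-3-oxoisoindolin-1-yl]-3-methylnaphthalen-1-yl acetate F4. Silylation of the primary alcohol (TBDPSCl, imidazole) comes back at 16; any aryl silyl ether formed is cleaved in the methanolysis of step 10.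

Step 11 (oxygenation of a hindered carbanion). The risk is that the flanked C3 carbanion reacts sluggishly or unselectively with O2. The fallback sets out from 18 and comes back at 20. The carbanion of 18 (KN(SiMe3)2, THF, −78 °C) is chlorinated with hexachloroethane, a halogen transfer that is less sensitive to hindrance, to give 3-[2,8-bis(benzyloxy)-6-methylnaphthalen-1-yl]-3-chloro-4-methoxy-2-{2-[(tert-butyldiphenylsilyl)oxy]ethyl}isoindolin-1-one F5. F5 ionises readily and is hydrolysed with aqueous NaHCO3 in THF to 20.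

**Further compounds**
F1 | step 13 | racemic 3'-hydroxy-7-methoxy-7'-methyl-2-{2-[(tert-butyldiphenylsilyl)oxy]ethyl}spiro[isoindoline-1,2'-naphtho[1,8-bc]furan]-3-one | COc1cccc2c1C1(Oc3cc(C)cc4ccc(O)c1c34)N(CCO[Si](c1ccccc1)(c1ccccc1)C(C)(C)C)C2=O
F2 | step 13 | (1S,4R)-camphanate ester of 23 at the 3'-oxygen (spiro configuration as in 23) | COc1cccc2c1[C@]1(Oc3cc(C)cc4ccc(OC(=O)[C@@]56CC[C@@](C)(C(=O)O5)C6(C)C)c1c34)N(CCO[Si](c1ccccc1)(c1ccccc1)C(C)(C)C)C2=O
F3 | step 9 | 9-methoxy-2,3-dihydrooxazolo[2,3-a]isoindol-5(9bH)-one (racemic) | COc1cccc2c1C1OCCN1C2=O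
F4 | step 9 | 7-hydroxy-8-[2-(2-hydroxyethyl)-7-methoxy-3-oxoisoindolin-1-yl]-3-methylnaphthalen-1-yl acetate (racemic) | COc1cccc2c1C(c1c(O)ccc3cc(C)cc(OC(C)=O)c13)N(CCO)C2=O
F5 | step 11 | 3-[2,8-bis(benzyloxy)-6-methylnaphthalen-1-yl]-3-chloro-4-methoxy-2-{2-[(tert-butyldiphenylsilyl)oxy]ethyl}isoindolin-1-one (racemic) | COc1cccc2c1C(Cl)(c1c(OCc3ccccc3)ccc3cc(C)cc(OCc4ccccc4)c13)N(CCO[Si](c1ccccc1)(c1ccccc1)C(C)(C)C)C2=O
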